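**Plan**

- Retrosynthesis first cuts the eight phenolic C–O bonds at C1/C3 of ring A and C3/C5 of rings B, C and D, each back to C–CHO. It then cuts the three diaryl ether bonds (ring A C2–O, ring B C4–O, ring C C4–O) and the ring D C4–O(benzyl) bond, each back to C–F.
- Enabling feature: each of those eight hydroxyls is ortho to an ether-type oxygen (C2–O of ring A, C4–O of rings B, C and D). A formyl group at each site therefore flanks the C–F carbon and activates it for SNAr, and is afterwards exchanged for oxygen by aryl migration.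
- All four rings come from one monomer, 2-fluoro-5-hydroxyisophthalaldehyde, made from 4-fluoro-3,5-dimethylphenol.
- Forward: no ring is formed. The chain is joined from ring D towards ring A: benzyl alcohol caps ring D, then three phenoxide/aryl fluoride couplings (D+C, DC+B, DCB+A) follow, with 4-methoxybenzyl (PMB) as temporary phenol protection.
- End game: eightfold Baeyer–Villiger oxidation, methanolysis of the formates, hydrogenolysis of the two benzyl ethers.
- Stereochemistry: the target is achiral and has no stereocentre, so nothing needs to be controlled.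

Key step: step 13

Remark on the chemistry: ring A is the phloroglucinol end (C2 carries the ether oxygen). Rings B and C are the inner rings (C1–O towards ring A, C4–O towards ring D). Ring D is the pyrogallol end (C1–O to ring C, C4–OH central). It is assumed that a formyl group next to a di-ortho-substituted aryloxy or benzyloxy oxygen behaves in the peracid oxidation like a simple ortho-alkoxybenzaldehyde.

**Route**

Step 1
Reactants: 1 4-fluoro-3,5-dimethylphenol
Product: 2 4-fluoro-3,5-dimethylphenyl acetate
Conditions: Ac2O, pyridine, DMAP (cat.), CH2Cl2, 0 °C → rt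
Reagents that add atoms: acetic anhydride, CC(=O)OC(C)=O
Why: O-acylation of the phenol; the acetate lowers the electron density of the ring so that the following radical bromination should stay at the benzylic positions.

Step 2
Reactants: 2 4-fluoro-3,5-dimethylphenyl acetate
Product: 3 3,5-bis(dibromomethyl)-4-fluorophenyl acetate
Conditions: NBS (4.6 equiv), AIBN (cat.), PhCF3, 90 °C, visible light
Reagents that add atoms: N-bromosuccinimide, O=C1CCC(=O)N1Br
Why: Wohl–Ziegler radical bromination; each methyl has one unhindered side, so geminal dibromination should be reached, while a third bromine is disfavoured sterically.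

Step 3
Reactants: 3 3,5-bis(dibromomethyl)-4-fluorophenyl acetate
Product: 5 2-fluoro-5-hydroxyisophthalaldehyde (2-fluoro-5-hydroxybenzene-1,3-dicarbaldehyde), via acetoxy dialdehyde 4 (not isolated)
Conditions: AgNO3 (4.4 equiv), 1,4-dioxane/H2O, 85 °C, dark; filter; then 2 M HCl, 70 °C
Reagents that add atoms: water, O
Why: silver-assisted hydrolysis of the two benzal bromides to formyl groups, followed by acid-catalysed hydrolysis of the aryl acetate in the same aqueous medium; the fluoride should survive because no strong nucleophile is present.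

Step 4
Reactants: 5 2-fluoro-5-hydroxyisophthalaldehyde; 6 4-methoxybenzyl chloride
Product: 7 2-fluoro-5-[(4-methoxybenzyl)oxy]isophthalaldehyde
Conditions: K2CO3, NaI (cat.), MeCN, 0 °C → rt
Reagents that add atoms: none
Why: Williamson O-alkylation; benzylic alkylation of the phenoxide should be much faster at this temperature than its attack on the C–F carbon of a second molecule.

Step 5
Reactants: 7 2-fluoro-5-[(4-methoxybenzyl)oxy]isophthalaldehyde; 8 benzyl alcohol
Product: 9 2-(benzyloxy)-5-[(4-methoxybenzyl)oxy]isophthalaldehyde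
Conditions: 8 (1.3 equiv), Cs2CO3, DMSO, rt
Reagents that add atoms: none
Why: SNAr (addition–elimination); the fluoride between two ortho formyl groups is displaced by benzyl alkoxide through a Meisenheimer adduct stabilised by both carbonyls.

Step 6
Reactants: 9 2-(benzyloxy)-5-[(4-methoxybenzyl)oxy]isophthalaldehyde
Product: 10 2-(benzyloxy)-5-hydroxyisophthalaldehyde (ring D phenol)
Conditions: TFA (10 vol%), anisole (5 equiv), CH2Cl2, 0 °C → rt
Reagents that add atoms: none
Why: acidolysis of the PMB ether with Friedel–Crafts capture of the 4-methoxybenzyl cation by anisole; the benzyl ether on the electron-poor ring ionises far more slowly and should remain.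

Step 7
Reactants: 10 2-(benzyloxy)-5-hydroxyisophthalaldehyde; 7 2-fluoro-5-[(4-methoxybenzyl)oxy]isophthalaldehyde
Product: 11 2-[4-(benzyloxy)-3,5-diformylphenoxy]-5-[(4-methoxybenzyl)oxy]isophthalaldehyde (rings D–C, tetra-aldehyde)
Conditions: K2CO3, DMSO, 50 °C, 7 (1.05 equiv)
Reagents that add atoms: none
Why: SNAr diaryl ether formation; the phenoxide of ring D adds to the C–F carbon activated by two ortho formyl groups, and the product carries no fluoride, so the chain cannot grow further.

Step 8
Reactants: 11 rings D–C tetra-aldehyde PMB ether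
Product: 12 2-[4-(benzyloxy)-3,5-diformylphenoxy]-5-hydroxyisophthalaldehyde (rings D–C phenol)
Conditions: TFA (10 vol%), anisole (5 equiv), CH2Cl2, 0 °C → rt
Reagents that add atoms: none
Why: the same PMB acidolysis as in step 6; aldehydes, the diaryl ether and the benzyl ether are stable to dilute TFA.

Step 9
Reactants: 12 rings D–C phenol; 7 2-fluoro-5-[(4-methoxybenzyl)oxy]isophthalaldehyde
Product: 13 2-{4-[4-(benzyloxy)-3,5-diformylphenoxy]-3,5-diformylphenoxy}-5-[(4-methoxybenzyl)oxy]isophthalaldehyde (rings D–C–B, hexa-aldehyde)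
Conditions: K2CO3, DMSO, 50 °C, 7 (1.05 equiv)
Reagents that add atoms: none
Why: second SNAr coupling of the same type; fluoride is a far better SNAr leaving site than the aryloxy group of the existing ether, so substitution should occur at C–F.

Step 10
Reactants: 13 rings D–C–B hexa-aldehyde PMB ether
Product: 14 2-{4-[4-(benzyloxy)-3,5-diformylphenoxy]-3,5-diformylphenoxy}-5-hydroxyisophthalaldehyde (rings D–C–B phenol)
Conditions: TFA (10 vol%), anisole (5 equiv), CH2Cl2, 0 °C → rt
Reagents that add atoms: none
Why: third PMB acidolysis under the conditions already used in steps 6 and 8.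

Step 11
Reactants: 5 2-fluoro-5-hydroxyisophthalaldehyde; 15 benzyl bromide
Product: 16 5-(benzyloxy)-2-fluoroisophthalaldehyde (ring A monomer)
Conditions: K2CO3, MeCN, 0 °C → rt
Reagents that add atoms: none
Why: Williamson O-benzylation of the phenol, run cold so that alkylation outpaces any intermolecular SNAr.

Step 12
Reactants: 14 rings D–C–B phenol; 16 5-(benzyloxy)-2-fluoroisophthalaldehyde
Product: 17 5-(benzyloxy)-2-(4-{4-[4-(benzyloxy)-3,5-diformylphenoxy]-3,5-diformylphenoxy}-3,5-diformylphenoxy)isophthalaldehyde (tetra-aryl ether octa-aldehyde)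
Conditions: K2CO3, DMSO, 50 °C, 16 (1.05 equiv)
Reagents that add atoms: none
Why: third SNAr diaryl ether formation, which installs ring A with its benzyl ether para to the new ether oxygen.

Step 13
Reactants: 17 tetra-aryl ether octa-aldehyde
Product: 18 octa-formate of the dibenzyl ether (17 with each CHO replaced by O–CHO)
Conditions: mCPBA (dried, 14 equiv), CH2Cl2, 0 °C → 40 °C; cold aq. Na2S2O3/NaHCO3 wash, used crude
Reagents that add atoms: meta-chloroperoxybenzoic acid, O=C(OO)c1cccc(Cl)c1
Why: Each formyl carbonyl adds the peracid to give a Criegee hemiperacetal, and a 1,2-shift of the ring carbon from carbon to the proximal peroxide oxygen with loss of 3-chlorobenzoate turns C–CHO into C–O–CHO at all eight sites. The closest known reaction is the Baeyer–Villiger (Dakin-type) oxidation of ortho-alkoxy- and ortho-aryloxybenzaldehydes, 2-alkoxyisophthalaldehydes included, to aryl formates. No ring closes and no stereocentre is created. The selectivity needed is aryl over hydride migration at every site, so that formates and not carboxylic acids result. It should be secured by the ether oxygen ortho to each migrating carbon (C2–O of ring A, C4–O of rings B, C and D), whose lone pair stabilises the electron-deficient migrating carbon, and by a formyloxy group withdrawing no more strongly from the meta position than the formyl group it replaces. Benzyl and diaryl ethers are inert to the peracid, and the anhydrous, unbuffered medium should keep the formates intact until step 14.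

Step 14
Reactants: 18 octa-formate of the dibenzyl ether
Product: 19 5-(benzyloxy)-2-(4-{4-[4-(benzyloxy)-3,5-dihydroxyphenoxy]-3,5-dihydroxyphenoxy}-3,5-dihydroxyphenoxy)benzene-1,3-diol (octa-phenol dibenzyl ether)
Conditions: HCl (cat.), degassed MeOH/THF, argon, 0 °C → rt
Reagents that add atoms: none
Why: acid-catalysed transesterification of the eight aryl formates to methyl formate; the acidic, oxygen-free medium should protect the polyphenol from autoxidation.

Step 15
Reactants: 19 octa-phenol dibenzyl ether
Product: 20 2-{4-[4-(3,4,5-trihydroxyphenoxy)-3,5-dihydroxyphenoxy]-3,5-dihydroxyphenoxy}benzene-1,3,5-triol (CNP0333502.0)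
Conditions: H2 (1 atm), Pd/C (10 wt% palladium on carbon), degassed MeOH/EtOAc, rt; filtration under argon
Reagents that add atoms: none
Why: catalytic hydrogenolysis of the two benzyl aryl ethers; diaryl ethers and the phenol rings are not reduced under these conditions.

**Compound list**

1 | 4-fluoro-3,5-dimethylphenol | Cc1cc(O)cc(C)c1F | starting material
2 | 4-fluoro-3,5-dimethylphenyl acetate | CC(=O)Oc1cc(C)c(F)c(C)c1 | intermediate
3 | 3,5-bis(dibromomethyl)-4-fluorophenyl acetate | CC(=O)Oc1cc(C(Br)Br)c(F)c(C(Br)Br)c1 | intermediate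
4 | 4-fluoro-3,5-diformylphenyl acetate (acetoxy dialdehyde, not isolated) | CC(=O)Oc1cc(C=O)c(F)c(C=O)c1 | intermediate
5 | 2-fluoro-5-hydroxyisophthalaldehyde | O=Cc1cc(O)cc(C=O)c1F | intermediate
6 | 4-methoxybenzyl chloride | COc1ccc(CCl)cc1 | starting material
7 | 2-fluoro-5-[(4-methoxybenzyl)oxy]isophthalaldehyde | COc1ccc(COc2cc(C=O)c(F)c(C=O)c2)cc1 | intermediate
8 | benzyl alcohol | OCc1ccccc1 | starting material
9 | 2-(benzyloxy)-5-[(4-methoxybenzyl)oxy]isophthalaldehyde | COc1ccc(COc2cc(C=O)c(OCc3ccccc3)c(C=O)c2)cc1 | intermediate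
10 | 2-(benzyloxy)-5-hydroxyisophthalaldehyde | O=Cc1cc(O)cc(C=O)c1OCc1ccccc1 | intermediate
11 | 2-[4-(benzyloxy)-3,5-diformylphenoxy]-5-[(4-methoxybenzyl)oxy]isophthalaldehyde | COc1ccc(COc2cc(C=O)c(Oc3cc(C=O)c(OCc4ccccc4)c(C=O)c3)c(C=O)c2)cc1 | intermediate
12 | 2-[4-(benzyloxy)-3,5-diformylphenoxy]-5-hydroxyisophthalaldehyde | O=Cc1cc(O)cc(C=O)c1Oc1cc(C=O)c(OCc2ccccc2)c(C=O)c1 | intermediate
13 | 2-{4-[4-(benzyloxy)-3,5-diformylphenoxy]-3,5-diformylphenoxy}-5-[(4-methoxybenzyl)oxy]isophthalaldehyde | COc1ccc(COc2cc(C=O)c(Oc3cc(C=O)c(Oc4cc(C=O)c(OCc5ccccc5)c(C=O)c4)c(C=O)c3)c(C=O)c2)cc1 | intermediate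
14 | 2-{4-[4-(benzyloxy)-3,5-diformylphenoxy]-3,5-diformylphenoxy}-5-hydroxyisophthalaldehyde | O=Cc1cc(O)cc(C=O)c1Oc1cc(C=O)c(Oc2cc(C=O)c(OCc3ccccc3)c(C=O)c2)c(C=O)c1 | intermediate
15 | benzyl bromide | BrCc1ccccc1 | starting material
16 | 5-(benzyloxy)-2-fluoroisophthalaldehyde | O=Cc1cc(OCc2ccccc2)cc(C=O)c1F | intermediate
17 | tetra-aryl ether octa-aldehyde, benzyl ethers on ring A para oxygen and ring D central oxygen | O=Cc1cc(OCc2ccccc2)cc(C=O)c1Oc1cc(C=O)c(Oc2cc(C=O)c(Oc3cc(C=O)c(OCc4ccccc4)c(C=O)c3)c(C=O)c2)c(C=O)c1 | intermediate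
18 | octa-formate of the dibenzyl ether | O=COc1cc(OCc2ccccc2)cc(OC=O)c1Oc1cc(OC=O)c(Oc2cc(OC=O)c(Oc3cc(OC=O)c(OCc4ccccc4)c(OC=O)c3)c(OC=O)c2)c(OC=O)c1 | intermediate
19 | octa-phenol dibenzyl ether | Oc1cc(OCc2ccccc2)cc(O)c1Oc1cc(O)c(Oc2cc(O)c(Oc3cc(O)c(OCc4ccccc4)c(O)c3)c(O)c2)c(O)c1 | intermediate
20 | 2-{4-[4-(3,4,5-trihydroxyphenoxy)-3,5-dihydroxyphenoxy]-3,5-dihydroxyphenoxy}benzene-1,3,5-triol (CNP0333502.0) | Oc1cc(O)c(Oc2cc(O)c(Oc3cc(O)c(Oc4cc(O)c(O)c(O)c4)c(O)c3)c(O)c2)c(O)c1 | target

**Step count and risks**

Total step count: 15. Longest linear sequence: 14 steps (steps 1–10 and 12–15, from 1 to 20); step 11 is a one-step branch from 5.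

Steps most likely to fail:

1. Step 13. Hydride instead of aryl migration may occur in some of the eight Criegee adducts, because each ring carries two formyl groups and the flanked ether oxygen is twisted out of conjugation. Oxidation may also stop part-way, giving mixtures of carboxylic acids and partly oxidised material. The fallback sets out from 17 and exchanges the migrating partner. Addition of MeMgBr (THF, −78 °C) to all eight formyl groups should give the octakis(1-hydroxyethyl) tetra-aryl ether F1 as a diastereomer mixture, whose stereocentres vanish in the next operation. Dess–Martin periodinane in CH2Cl2 should give the octa-acetyl tetra-aryl ether F2. Baeyer–Villiger oxidation with CF3CO3H (from trifluoroacetic anhydride and urea–hydrogen peroxide, Na2HPO4, CH2Cl2) can then only proceed by aryl migration, since methyl is the poorest migrating group, and should give the octa-acetate F3. Acidic methanolysis (HCl, degassed MeOH) returns to the route at 19.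

2. Step 12 (and, to a lesser degree, steps 7 and 9). The weakly nucleophilic phenoxide needs warming, and it may then attack an already formed diformyl-flanked diaryl ether carbon (C4 of ring C) instead of the C–F carbon. Such ether exchange would scramble the chain lengths. The fallback sets out from 14 and removes the activation from the rings already in place. Acetalisation of its six formyl groups (ethylene glycol, p-TsOH cat., toluene, Dean–Stark) should give the hexakis(1,3-dioxolan-2-yl) trimer phenol F4, a more nucleophilic phenol whose rings are inert to SNAr. Coupling with 16 (K2CO3, DMSO, 50 °C) should give the tetra-aryl ether dialdehyde hexa-acetal F5, in which only ring A is activated and any exchange is degenerate. Hydrolysis with 2 M HCl in THF returns to the route at 17.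

3. Step 5. Benzyl alkoxide may engage the two formyl groups (hemiacetal formation, hydride transfer of the Cannizzaro–Tishchenko type) faster than it displaces fluoride from the ring deactivated by the para alkoxy group. The fallback sets out from 7 and makes the benzyl–oxygen bond at the benzylic carbon instead. Displacement of fluoride by hydroxide (K2CO3, DMSO/H2O, 60 °C) should give 2-hydroxy-5-[(4-methoxybenzyl)oxy]isophthalaldehyde F6 as its stabilised phenoxide. O-Benzylation with 15 (K2CO3, DMF, 60 °C) returns to the route at 9.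

Further compounds
F1 | step 13 | octakis(1-hydroxyethyl) tetra-aryl ether dibenzyl ether (diastereomer mixture, configuration unassigned) | CC(O)c1cc(OCc2ccccc2)cc(C(C)O)c1Oc1cc(C(C)O)c(Oc2cc(C(C)O)c(Oc3cc(C(C)O)c(OCc4ccccc4)c(C(C)O)c3)c(C(C)O)c2)c(C(C)O)c1
F2 | step 13 | octa-acetyl tetra-aryl ether dibenzyl ether | CC(=O)c1cc(OCc2ccccc2)cc(C(C)=O)c1Oc1cc(C(C)=O)c(Oc2cc(C(C)=O)c(Oc3cc(C(C)=O)c(OCc4ccccc4)c(C(C)=O)c3)c(C(C)=O)c2)c(C(C)=O)c1
F3 | step 13 | octa-acetate of the dibenzyl ether | CC(=O)Oc1cc(OCc2ccccc2)cc(OC(C)=O)c1Oc1cc(OC(C)=O)c(Oc2cc(OC(C)=O)c(Oc3cc(OC(C)=O)c(OCc4ccccc4)c(OC(C)=O)c3)c(OC(C)=O)c2)c(OC(C)=O)c1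
F4 | step 12 | hexakis(1,3-dioxolan-2-yl) trimer phenol (14 with each formyl group as its ethylene acetal) | Oc1cc(C2OCCO2)c(Oc2cc(C3OCCO3)c(Oc3cc(C4OCCO4)c(OCc4ccccc4)c(C4OCCO4)c3)c(C3OCCO3)c2)c(C2OCCO2)c1
F5 | step 12 | tetra-aryl ether with ring A as dialdehyde and rings B, C and D as bis(1,3-dioxolan-2-yl) units | O=Cc1cc(OCc2ccccc2)cc(C=O)c1Oc1cc(C2OCCO2)c(Oc2cc(C3OCCO3)c(Oc3cc(C4OCCO4)c(OCc4ccccc4)c(C4OCCO4)c3)c(C3OCCO3)c2)c(C2OCCO2)c1
F6 | step 5 | 2-hydroxy-5-[(4-methoxybenzyl)oxy]isophthalaldehyde | COc1ccc(COc2cc(C=O)c(O)c(C=O)c2)cc1
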